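**Assumption:** the target has no stereocentre and is achiral, so there is no enantiomer to select. The task is the constitution only: a 27-membered ring of 26 carbons and one ring oxygen.

## Retrosynthetic overview

1. Open the ring C(=O)–O bond of 26-hexacosanolide and take the acyl carbon down to CH2OH. This gives symmetrical hexacosane-1,26-diol, and the forward reaction is a dehydrogenative C–O ring closure.
2. Both ends of the diol are identical, so oxidation at either end gives the same lactone. No protecting group or end differentiation is needed.
3. Cut hexacosane-1,26-diol into C11 + C4 + C11 (at C11–C12 and C15–C16). This gives two 11-bromoundecan-1-ol and 1,4-dibromobutane, the latter used as its di-Grignard reagent.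
4. Ring order: there is one ring only, the 27-membered lactone, closed in the last step.

## Route

**Step 1**
Reactants: 1 11-bromoundecan-1-ol (2.2 equiv); 2 1,4-dibromobutane (1.0 equiv)
Product: 5 hexacosane-1,26-diol, via butane-1,4-diylbis(magnesium bromide) 3 (not isolated), via chloromagnesium 11-bromoundecan-1-olate 4 (not isolated)
Conditions: flask A: 2, Mg (3 equiv), THF, 40 °C, slow addition, titrate; flask B: 1, MeMgCl (1.0 equiv per OH), THF, −20 °C, then Li2CuCl4 (3 mol%), NMP (4 equiv); A into B over 2 h, 0 °C to rt, 12 h; 1 M HCl; recrystallise from toluene
Reagents that add atoms: none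
Why: Kochi-type copper-catalysed C(sp3)–C(sp3) cross-coupling, in which the alkylcopper species formed from 3 displaces the primary bromide of 4 at both ends of the C4 unit (11 + 4 + 11 = 26 carbons); the hydroxyl is masked in the flask as an unreactive magnesium alkoxide so that none of 3 is protonated to a chain-capping butyl Grignard, the bromide is kept in excess to drive the second coupling, and no stereocentre is formed.

**Step 2**
Reactants: 5 hexacosane-1,26-diol
Product: 8 26-hexacosanolide (oxacycloheptacosan-2-one), via 26-hydroxyhexacosanal 6 (not isolated), via oxacycloheptacosan-2-ol 7 (not isolated)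
Conditions: RuHCl(CO)[HN(CH2CH2PPh2)2] (4 mol%), KOtBu (8 mol%), toluene (2 mM in 5, solution pre-dried at reflux through 4 Å sieves), reflux, slow Ar sweep, 36 h; AcOH quench; silica plug (hexane/EtOAc)
Reagents that add atoms: none
Why: Proposed new method: the amido-ruthenium hydride formed from the precatalyst and KOtBu removes H2 from either (equivalent) CH2OH end by outer-sphere metal–ligand bifunctional hydrogen transfer to give 6, the distal OH adds to the CHO to make the ring-closing C–O bond in lactol 7, and the same catalyst dehydrogenates 7 to 8 while H2 leaves the open refluxing system; at 2 mM (4 mM in OH) the effective molarity of a strain-free 27-membered ring (about 0.02–0.05 M) exceeds the OH concentration so closure outruns dimerisation, the potassium alkoxide keeps all ester links in ring–chain equilibrium so that linear or cyclic oligomers back-bite to the monomeric lactone (estimated at over 90% at this dilution), and any dialdehyde from double oxidation re-enters through a ruthenium hydride-shuttle (Tishchenko-type) path to the same product; the closest known reaction type is acceptorless dehydrogenative coupling of primary alcohols to esters and lactonisation of 1,4- and 1,5-diols by ruthenium pincer complexes, which with longer diols has only been run concentrated to give polyesters and has not been used to close a large ring.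

## Compound list

1 | 11-bromoundecan-1-ol | OCCCCCCCCCCCBr | starting material
2 | 1,4-dibromobutane | BrCCCCBr | starting material
3 | butane-1,4-diylbis(magnesium bromide), not isolated | Br[Mg]CCCC[Mg]Br | intermediate
4 | chloromagnesium 11-bromoundecan-1-olate, not isolated | Cl[Mg]OCCCCCCCCCCCBr | intermediate
5 | hexacosane-1,26-diol | OCCCCCCCCCCCCCCCCCCCCCCCCCCO | intermediate
6 | 26-hydroxyhexacosanal, not isolated | O=CCCCCCCCCCCCCCCCCCCCCCCCCCO | intermediate
7 | oxacycloheptacosan-2-ol (27-membered lactol, racemic transient centre, not isolated) | OC1CCCCCCCCCCCCCCCCCCCCCCCCCO1 | intermediate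
8 | 26-hexacosanolide (oxacycloheptacosan-2-one), achiral | O=C1CCCCCCCCCCCCCCCCCCCCCCCCCO1 | target

## Step count and risks

Total step count: 2. Longest linear sequence: 2.

The route has only two steps, so both are ranked. Step 1 is entered twice, once for each of its in-flask stages, because they fail for different reasons.

**A. Step 2 (the new ring closure), the most likely to fail.**
- Turnover may be slow at 2 mM.
- Trace water can turn 6 into a carboxylate that consumes the base and binds ruthenium.
- The oligomer share may be higher than the ring–chain estimate.

The fallback uses known chemistry, sets out from 5 and comes back at 8. Diol 5 is monobrominated with 48% aqueous HBr in refluxing toluene to 26-bromohexacosan-1-ol F1. This is oxidised with CrO3/H2SO4 in acetone–CH2Cl2 to 26-bromohexacosanoic acid F2. F2 is then added by syringe pump to Cs2CO3 in DMF at 80 °C (final 3 mM). The caesium carboxylate displaces the terminal bromide in an SN2 macrolactonisation, again closing the ring through a C–O bond, to give 8.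

**B. Step 1, coupling stage (3 plus 4 to 5).**
- The second coupling may stay incomplete.
- The bromide may be reduced or eliminated.
- Either outcome leaves monofunctional alcohols that would cap chains in step 2.

The fallback replaces cross-coupling by olefination and hydrogenation, sets out from 1 and comes back at 5. Compound 1 is heated with PPh3 in MeCN to give (11-hydroxyundecyl)triphenylphosphonium bromide F3. Succinaldehyde F4 is made fresh by hydrolysis of 2,5-dimethoxytetrahydrofuran in water at 90 °C. F3 (2 equiv) is treated with NaN(SiMe3)2 (4 equiv) in THF at −78 °C and then with F4. The double Wittig reaction gives (11Z,15Z)-hexacosa-11,15-diene-1,26-diol F5 (11 + 4 + 11 carbons). Hydrogenation (H2, Pd/C, THF/EtOH, 50 °C) gives 5.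

**C. Step 1, formation of di-Grignard 3.**
- Wurtz coupling of 2 would give a C8 di-Grignard and hence a C30 homologue of 5 that is hard to remove.
- A low titre or partial protonation would give chain-capping butyl ends.

The fallback reverses the polarity, sets out from 1 and 2 and comes back at 5. Compound 1 is protected with 3,4-dihydro-2H-pyran and pyridinium p-toluenesulfonate in CH2Cl2 as 2-[(11-bromoundecyl)oxy]tetrahydro-2H-pyran F6. This is converted with Mg in THF into {11-[(tetrahydro-2H-pyran-2-yl)oxy]undecyl}magnesium bromide F7. F7 (2.3 equiv) is coupled with 2 as the bis-electrophile (Li2CuCl4 3 mol%, NMP, THF, 0 °C to rt) to give 1,26-bis[(tetrahydro-2H-pyran-2-yl)oxy]hexacosane F8. Acetal cleavage (TsOH, MeOH/THF, 50 °C) releases 5.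

## Further compounds

F1 | step 2 | 26-bromohexacosan-1-ol | OCCCCCCCCCCCCCCCCCCCCCCCCCCBr
F2 | step 2 | 26-bromohexacosanoic acid | OC(=O)CCCCCCCCCCCCCCCCCCCCCCCCCBr
F3 | step 1 | (11-hydroxyundecyl)triphenylphosphonium bromide | OCCCCCCCCCCC[P+](c1ccccc1)(c1ccccc1)c1ccccc1.[Br-]
F4 | step 1 | succinaldehyde (butanedial) | O=CCCC=O
F5 | step 1 | (11Z,15Z)-hexacosa-11,15-diene-1,26-diol | OCCCCCCCCCC/C=C\CC/C=C\CCCCCCCCCCO
F6 | step 1 | 2-[(11-bromoundecyl)oxy]tetrahydro-2H-pyran (racemic) | BrCCCCCCCCCCCOC1CCCCO1
F7 | step 1 | {11-[(tetrahydro-2H-pyran-2-yl)oxy]undecyl}magnesium bromide (racemic) | Br[Mg]CCCCCCCCCCCOC1CCCCO1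
F8 | step 1 | 1,26-bis[(tetrahydro-2H-pyran-2-yl)oxy]hexacosane (mixture of acetal diastereomers) | O1CCCCC1OCCCCCCCCCCCCCCCCCCCCCCCCCCOC1CCCCO1
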